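The furan of the 2-aryl-3-benzylbenzofuran is read as a masked ketone: O1, C2 (bearing ring A) and C3 (bearing the CH2 link to ring D) are the enol of the dihydrochalcone ring A–CO–CH2–CH2–ring D. One palladium-catalysed operation joins this ketone to an ortho-bromoiodoarene, forming C3–C3a at the iodide and O1–C7a at the bromide, so the furan ring and the 6-oxygenated benzo ring arrive together. The precursor is a MOM-protected dihydrochalcone with one enolisable CH2 and a silyl-protected hydroxyethyl arm on ring D, later oxidised to the arylacetic acid that builds the 3-arylcoumarin. Both 1,1-dimethylallyl groups stem from one aromatic Claisen rearrangement.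

Key step: step 17

Assumption: 3-bromo-4-iodophenol and methyl (2,4-dihydroxyphenyl)acetate are bought; compounds 5, 8 and 24 are racemic, the target has no stereocentre, and the E double bond of 21 is reduced in the next step.

**Ring A ketone and the coumarin aldehyde (steps 1–8)**

Step 1
Reactants: 1 2,4-dihydroxybenzaldehyde; 2 1-bromo-3-methylbut-2-ene (prenyl bromide)
Product: 3 2-hydroxy-4-[(3-methylbut-2-en-1-yl)oxy]benzaldehyde
Conditions: K2CO3 (1.1 equiv), acetone, reflux
Reagents that add atoms: none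
Why: Williamson ether synthesis; the 2-OH is held in a hydrogen bond to the formyl oxygen, so the more acidic 4-OH should be alkylated selectively.

Step 2
Reactants: 3 2-hydroxy-4-[(3-methylbut-2-en-1-yl)oxy]benzaldehyde
Product: 4 2-(methoxymethoxy)-4-[(3-methylbut-2-en-1-yl)oxy]benzaldehyde
Conditions: NaH (1.2 equiv), MOMCl (1.2 equiv), DMF, 0 °C to rt
Reagents that add atoms: chloromethyl methyl ether, COCCl
Why: O-alkylation of the sodium phenoxide (MOM protection); capping the chelated 2-OH removes the hydrogen-bond bias that would otherwise steer the coming rearrangement to C3.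

Step 3
Reactants: 4 2-(methoxymethoxy)-4-[(3-methylbut-2-en-1-yl)oxy]benzaldehyde
Product: 6 4-hydroxy-2-(methoxymethoxy)-5-(2-methylbut-3-en-2-yl)benzaldehyde, via ortho-dienone 5 (not isolated)
Conditions: N,N-diethylaniline, 190 °C, argon, sealed tube
Reagents that add atoms: none
Why: Aromatic Claisen rearrangement, a [3,3]-sigmatropic shift that inverts the prenyl unit so that its CMe2 carbon bonds to the ring, followed by tautomerisation of dienone 5; C5 should be preferred because C3 is flanked by two oxygen substituents, and the basic solvent disfavours acid-induced ring closure of the product.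

Step 4
Reactants: 6 4-hydroxy-2-(methoxymethoxy)-5-(2-methylbut-3-en-2-yl)benzaldehyde
Product: 7 2,4-bis(methoxymethoxy)-5-(2-methylbut-3-en-2-yl)benzaldehyde
Conditions: NaH (1.3 equiv), MOMCl (1.3 equiv), DMF, 0 °C to rt
Reagents that add atoms: chloromethyl methyl ether, COCCl
Why: MOM protection of the phenoxide; the small, highly reactive chloro ether should reach the oxygen next to the quaternary carbon without difficulty.

Step 5
Reactants: 7 2,4-bis(methoxymethoxy)-5-(2-methylbut-3-en-2-yl)benzaldehyde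
Product: 8 1-[2,4-bis(methoxymethoxy)-5-(2-methylbut-3-en-2-yl)phenyl]ethan-1-ol (racemic)
Conditions: MeMgBr (1.3 equiv), THF, 0 °C; then aq NH4Cl
Reagents that add atoms: methylmagnesium bromide, C[Mg]Br
Why: Grignard addition to a non-enolisable aryl aldehyde; acetals and the isolated alkene are inert, and the new stereocentre is lost in the next step.

Step 6
Reactants: 8 1-[2,4-bis(methoxymethoxy)-5-(2-methylbut-3-en-2-yl)phenyl]ethan-1-ol
Product: 9 1-[2,4-bis(methoxymethoxy)-5-(2-methylbut-3-en-2-yl)phenyl]ethan-1-one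
Conditions: activated MnO2 (15 equiv), CH2Cl2, rt
Reagents that add atoms: none
Why: MnO2 oxidation of a benzylic secondary alcohol under neutral heterogeneous conditions, which should spare the MOM ethers and the terminal alkene.

Step 7
Reactants: 6 4-hydroxy-2-(methoxymethoxy)-5-(2-methylbut-3-en-2-yl)benzaldehyde
Product: 10 2,4-dihydroxy-5-(2-methylbut-3-en-2-yl)benzaldehyde
Conditions: HCl (1.25 M in MeOH), rt to 40 °C; aq NaHCO3 work-up
Reagents that add atoms: none
Why: Acid-catalysed acetal exchange (MOM cleavage) with methanol; the monosubstituted alkene is too weakly basic to be protonated by dilute methanolic HCl.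

Step 8
Reactants: 10 2,4-dihydroxy-5-(2-methylbut-3-en-2-yl)benzaldehyde
Product: 11 2-hydroxy-4-(methoxymethoxy)-5-(2-methylbut-3-en-2-yl)benzaldehyde
Conditions: MOMCl (1.05 equiv), K2CO3 (1.2 equiv), acetone, 0 °C to rt
Reagents that add atoms: chloromethyl methyl ether, COCCl
Why: Selective Williamson-type MOM etherification of the non-chelated 4-OH, the same hydrogen-bond differentiation as in step 1, leaving the 2-OH free for the later ester formation.

**Ring D aldehyde (steps 9–13)**

Step 9
Reactants: 12 methyl (2,4-dihydroxyphenyl)acetate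
Product: 13 methyl [2,4-bis(methoxymethoxy)phenyl]acetate
Conditions: MOMCl (3 equiv), i-Pr2NEt (4 equiv), CH2Cl2, 0 °C to rt
Reagents that add atoms: chloromethyl methyl ether, COCCl
Why: Amine-mediated MOM protection of both phenols; the mild base avoids phenoxide attack on the neighbouring ester (lactonisation to the benzofuranone).

Step 10
Reactants: 13 methyl [2,4-bis(methoxymethoxy)phenyl]acetate
Product: 14 2-[2,4-bis(methoxymethoxy)phenyl]ethan-1-ol
Conditions: LiAlH4 (1.0 equiv), THF, 0 °C; then H2O, aq NaOH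
Reagents that add atoms: none
Why: Hydride reduction of the ester to the primary alcohol; MOM ethers are inert to LiAlH4.

Step 11
Reactants: 14 2-[2,4-bis(methoxymethoxy)phenyl]ethan-1-ol
Product: 15 {2-[2,4-bis(methoxymethoxy)phenyl]ethoxy}(tert-butyl)dimethylsilane
Conditions: TBSCl (1.2 equiv), imidazole (2 equiv), CH2Cl2, rt
Reagents that add atoms: tert-butyldimethylsilyl chloride, CC(C)(C)[Si](C)(C)Cl
Why: Imidazole-promoted silylation of a primary alcohol gives a base-stable, fluoride-labile ether orthogonal to MOM.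

Step 12
Reactants: 15 {2-[2,4-bis(methoxymethoxy)phenyl]ethoxy}(tert-butyl)dimethylsilane
Product: 16 {2-[5-bromo-2,4-bis(methoxymethoxy)phenyl]ethoxy}(tert-butyl)dimethylsilane
Conditions: NBS (1.05 equiv), MeCN, 0 °C
Reagents that add atoms: N-bromosuccinimide, O=C1CCC(=O)N1Br
Why: Electrophilic aromatic bromination; C5 is para to one MOM-oxygen and ortho to the other, whereas C3 between the two acetals is shielded and C6 is not activated.

Step 13
Reactants: 16 {2-[5-bromo-2,4-bis(methoxymethoxy)phenyl]ethoxy}(tert-butyl)dimethylsilane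
Product: 18 5-(2-{[tert-butyl(dimethyl)silyl]oxy}ethyl)-2,4-bis(methoxymethoxy)benzaldehyde, via aryllithium 17 (not isolated)
Conditions: n-BuLi (1.1 equiv), THF, −78 °C; DMF (3 equiv), −78 to 0 °C; then aq NH4Cl
Reagents that add atoms: N,N-dimethylformamide, CN(C)C=O
Why: Bromine–lithium exchange, faster than deprotonation at C3 at −78 °C, followed by formylation of the aryllithium with DMF (Bouveault-type).

**Aryl dihalide (step 14)**

Step 14
Reactants: 19 3-bromo-4-iodophenol
Product: 20 2-bromo-1-iodo-4-(methoxymethoxy)benzene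
Conditions: NaH (1.2 equiv), MOMCl (1.2 equiv), THF, 0 °C to rt
Reagents that add atoms: chloromethyl methyl ether, COCCl
Why: MOM protection of the phenoxide; both carbon–halogen bonds are inert to these conditions.

**Assembly and endgame (steps 15–21)**

Step 15
Reactants: 9 1-[2,4-bis(methoxymethoxy)-5-(2-methylbut-3-en-2-yl)phenyl]ethan-1-one; 18 5-(2-{[tert-butyl(dimethyl)silyl]oxy}ethyl)-2,4-bis(methoxymethoxy)benzaldehyde
Product: 21 (E)-chalcone of ring A ketone 9 and ring D aldehyde 18
Conditions: KOH (5 equiv), EtOH/H2O, rt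
Reagents that add atoms: none
Why: Claisen–Schmidt condensation between a methyl ketone and a non-enolisable aldehyde; E1cB dehydration gives the conjugated E-enone, and MOM and primary TBS ethers tolerate cold ethanolic KOH.

Step 16
Reactants: 21 (E)-chalcone
Product: 23 1-[2,4-bis(methoxymethoxy)-5-(2-methylbut-3-en-2-yl)phenyl]-3-[5-(2-{[tert-butyl(dimethyl)silyl]oxy}ethyl)-2,4-bis(methoxymethoxy)phenyl]propan-1-one, via silyl enol ether 22 (not isolated)
Conditions: [(Ph3P)CuH]6 (5 mol %), PhMe2SiH (1.5 equiv), toluene, rt; then K2CO3 (cat.), MeOH, rt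
Reagents that add atoms: none
Why: Copper hydride conjugate reduction delivers hydride to the enone beta-carbon and the enolate is silylated, then methanolysed; the unactivated terminal alkene is not a substrate, unlike under catalytic hydrogenation.

Step 17
Reactants: 23 dihydrochalcone (ring A–CO–CH2–CH2–ring D); 20 2-bromo-1-iodo-4-(methoxymethoxy)benzene
Product: 25 2-[2,4-bis(methoxymethoxy)-5-(2-methylbut-3-en-2-yl)phenyl]-3-{[5-(2-{[tert-butyl(dimethyl)silyl]oxy}ethyl)-2,4-bis(methoxymethoxy)phenyl]methyl}-6-(methoxymethoxy)-1-benzofuran, via alpha-(2-bromoaryl) ketone 24 (not isolated)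
Conditions: Pd2(dba)3 (5 mol %), bis[2-(diphenylphosphino)phenyl] ether (DPEphos, 12 mol %), Cs2CO3 (3 equiv), toluene, 110 °C
Reagents that add atoms: none
Why: Zerovalent palladium inserts into the C–I bond of 20 well before the C–Br bond, the caesium enolate of 23 (its CO–CH2 is the only enolisable position) replaces iodide on divalent palladium, and C–C reductive elimination gives ketone 24, which fixes C3–C3a. The now more acidic 24 re-enolises, a second oxidative addition into the neighbouring C–Br bond gives an oxygen-bound six-membered palladacycle, and C–O reductive elimination closes the five-membered furan by intramolecular enolate O-arylation (O1–C7a), the ketone oxygen becoming O1. The closest known chemistry is the palladium-catalysed alpha-arylation of alkyl aryl ketones and its tandem extension with ortho-dihaloarenes to 2,3-disubstituted benzofurans. No stereocentre is set, since the transient one in 24 disappears on enolisation. The step needs iodide-before-bromide selectivity, secured by the faster oxidative addition of the C–I bond, which places the MOM-oxygen at C6; it also needs enolate arylation to outrun Heck insertion of the terminal alkene, which the adjacent quaternary carbon and the high enolate concentration should favour.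

Step 18
Reactants: 25 silyl-protected benzofuran
Product: 26 2-[5-({2-[2,4-bis(methoxymethoxy)-5-(2-methylbut-3-en-2-yl)phenyl]-6-(methoxymethoxy)-1-benzofuran-3-yl}methyl)-2,4-bis(methoxymethoxy)phenyl]ethan-1-ol
Conditions: Bu4NF (1.2 equiv), THF, 0 °C to rt
Reagents that add atoms: none
Why: Fluoride-induced desilylation, driven by the Si–F bond, leaves the MOM ethers and the alkene untouched.

Step 19
Reactants: 26 benzofuran primary alcohol
Product: 28 [5-({2-[2,4-bis(methoxymethoxy)-5-(2-methylbut-3-en-2-yl)phenyl]-6-(methoxymethoxy)-1-benzofuran-3-yl}methyl)-2,4-bis(methoxymethoxy)phenyl]acetic acid, via arylacetaldehyde 27 (not isolated)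
Conditions: TEMPO (0.2 equiv), PhI(OAc)2 (2.5 equiv), MeCN/H2O 1:1, rt
Reagents that add atoms: water, O
Why: Oxoammonium-mediated (TEMPO/PhI(OAc)2) oxidation of the primary alcohol to the aldehyde and, through its hydrate, to the acid; the chlorine-free medium avoids halogenation of the electron-rich rings.

Step 20
Reactants: 28 ring D arylacetic acid; 11 2-hydroxy-4-(methoxymethoxy)-5-(2-methylbut-3-en-2-yl)benzaldehyde
Product: 30 hexa-MOM ether of the target (3-arylcoumarin), via aryl ester 29 (not isolated)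
Conditions: DCC (1.2 equiv), DMAP (0.2 equiv), CH2Cl2, 0 °C to rt; then DBU (1 equiv), rt
Reagents that add atoms: none
Why: Steglich esterification of the salicylaldehyde 2-OH followed by base-mediated intramolecular Knoevenagel condensation of the activated arylacetate CH2 onto the ortho formyl group (Perkin-type coumarin synthesis); the lactone tether enforces the cis geometry of the new C3–C4 double bond.

Step 21
Reactants: 30 hexa-MOM ether of the target
Product: 31 3-[5-({2-[2,4-dihydroxy-5-(2-methylbut-3-en-2-yl)phenyl]-6-hydroxy-1-benzofuran-3-yl}methyl)-2,4-dihydroxyphenyl]-7-hydroxy-6-(2-methylbut-3-en-2-yl)-2H-chromen-2-one (CNP0380243.0)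
Conditions: HCl (1.25 M in MeOH)/THF, 40 °C, argon
Reagents that add atoms: none
Why: Acid-catalysed transacetalisation of all six MOM ethers to methanol; the benzofuran and coumarin are acid-stable, and the monosubstituted alkenes should resist protonation under dilute methanolic HCl.

**Compound list**

1 | 2,4-dihydroxybenzaldehyde | O=Cc1ccc(O)cc1O | starting material
2 | 1-bromo-3-methylbut-2-ene (prenyl bromide) | CC(C)=CCBr | starting material
3 | 2-hydroxy-4-[(3-methylbut-2-en-1-yl)oxy]benzaldehyde | CC(C)=CCOc1ccc(C=O)c(O)c1 | intermediate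
4 | 2-(methoxymethoxy)-4-[(3-methylbut-2-en-1-yl)oxy]benzaldehyde | CC(C)=CCOc1ccc(C=O)c(OCOC)c1 | intermediate
5 | ortho-dienone, 4-formyl-3-(methoxymethoxy)-6-(2-methylbut-3-en-2-yl)cyclohexa-2,4-dien-1-one (racemic, not isolated) | O=C1C=C(OCOC)C(C=O)=CC1C(C)(C)C=C | intermediate
6 | 4-hydroxy-2-(methoxymethoxy)-5-(2-methylbut-3-en-2-yl)benzaldehyde | C=CC(C)(C)c1cc(C=O)c(OCOC)cc1O | intermediate
7 | 2,4-bis(methoxymethoxy)-5-(2-methylbut-3-en-2-yl)benzaldehyde | C=CC(C)(C)c1cc(C=O)c(OCOC)cc1OCOC | intermediate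
8 | 1-[2,4-bis(methoxymethoxy)-5-(2-methylbut-3-en-2-yl)phenyl]ethan-1-ol (racemic) | C=CC(C)(C)c1cc(C(C)O)c(OCOC)cc1OCOC | intermediate
9 | 1-[2,4-bis(methoxymethoxy)-5-(2-methylbut-3-en-2-yl)phenyl]ethan-1-one | C=CC(C)(C)c1cc(C(C)=O)c(OCOC)cc1OCOC | intermediate
10 | 2,4-dihydroxy-5-(2-methylbut-3-en-2-yl)benzaldehyde | C=CC(C)(C)c1cc(C=O)c(O)cc1O | intermediate
11 | 2-hydroxy-4-(methoxymethoxy)-5-(2-methylbut-3-en-2-yl)benzaldehyde | C=CC(C)(C)c1cc(C=O)c(O)cc1OCOC | intermediate
12 | methyl (2,4-dihydroxyphenyl)acetate | COC(=O)Cc1ccc(O)cc1O | starting material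
13 | methyl [2,4-bis(methoxymethoxy)phenyl]acetate | COC(=O)Cc1ccc(OCOC)cc1OCOC | intermediate
14 | 2-[2,4-bis(methoxymethoxy)phenyl]ethan-1-ol | OCCc1ccc(OCOC)cc1OCOC | intermediate
15 | {2-[2,4-bis(methoxymethoxy)phenyl]ethoxy}(tert-butyl)dimethylsilane | CC(C)(C)[Si](C)(C)OCCc1ccc(OCOC)cc1OCOC | intermediate
16 | {2-[5-bromo-2,4-bis(methoxymethoxy)phenyl]ethoxy}(tert-butyl)dimethylsilane | CC(C)(C)[Si](C)(C)OCCc1cc(Br)c(OCOC)cc1OCOC | intermediate
17 | aryllithium, [5-(2-{[tert-butyl(dimethyl)silyl]oxy}ethyl)-2,4-bis(methoxymethoxy)phenyl]lithium (not isolated) | [Li]c1cc(CCO[Si](C)(C)C(C)(C)C)c(OCOC)cc1OCOC | intermediate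
18 | 5-(2-{[tert-butyl(dimethyl)silyl]oxy}ethyl)-2,4-bis(methoxymethoxy)benzaldehyde | O=Cc1cc(CCO[Si](C)(C)C(C)(C)C)c(OCOC)cc1OCOC | intermediate
19 | 3-bromo-4-iodophenol | Oc1ccc(I)c(Br)c1 | starting material
20 | 2-bromo-1-iodo-4-(methoxymethoxy)benzene | COCOc1ccc(I)c(Br)c1 | intermediate
21 | (E)-1-[2,4-bis(methoxymethoxy)-5-(2-methylbut-3-en-2-yl)phenyl]-3-[5-(2-{[tert-butyl(dimethyl)silyl]oxy}ethyl)-2,4-bis(methoxymethoxy)phenyl]prop-2-en-1-one | C=CC(C)(C)c1cc(C(=O)/C=C/c2cc(CCO[Si](C)(C)C(C)(C)C)c(OCOC)cc2OCOC)c(OCOC)cc1OCOC | intermediate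
22 | dimethyl(phenyl)silyl enol ether of 23 (double-bond geometry undefined, not isolated) | C=CC(C)(C)c1cc(C(O[Si](C)(C)c2ccccc2)=CCc2cc(CCO[Si](C)(C)C(C)(C)C)c(OCOC)cc2OCOC)c(OCOC)cc1OCOC | intermediate
23 | 1-[2,4-bis(methoxymethoxy)-5-(2-methylbut-3-en-2-yl)phenyl]-3-[5-(2-{[tert-butyl(dimethyl)silyl]oxy}ethyl)-2,4-bis(methoxymethoxy)phenyl]propan-1-one | C=CC(C)(C)c1cc(C(=O)CCc2cc(CCO[Si](C)(C)C(C)(C)C)c(OCOC)cc2OCOC)c(OCOC)cc1OCOC | intermediate
24 | 1-[2,4-bis(methoxymethoxy)-5-(2-methylbut-3-en-2-yl)phenyl]-2-[2-bromo-4-(methoxymethoxy)phenyl]-3-[5-(2-{[tert-butyl(dimethyl)silyl]oxy}ethyl)-2,4-bis(methoxymethoxy)phenyl]propan-1-one (racemic, not isolated) | C=CC(C)(C)c1cc(C(=O)C(Cc2cc(CCO[Si](C)(C)C(C)(C)C)c(OCOC)cc2OCOC)c2ccc(OCOC)cc2Br)c(OCOC)cc1OCOC | intermediate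
25 | 2-[2,4-bis(methoxymethoxy)-5-(2-methylbut-3-en-2-yl)phenyl]-3-{[5-(2-{[tert-butyl(dimethyl)silyl]oxy}ethyl)-2,4-bis(methoxymethoxy)phenyl]methyl}-6-(methoxymethoxy)-1-benzofuran | C=CC(C)(C)c1cc(-c2oc3cc(OCOC)ccc3c2Cc2cc(CCO[Si](C)(C)C(C)(C)C)c(OCOC)cc2OCOC)c(OCOC)cc1OCOC | intermediate
26 | 2-[5-({2-[2,4-bis(methoxymethoxy)-5-(2-methylbut-3-en-2-yl)phenyl]-6-(methoxymethoxy)-1-benzofuran-3-yl}methyl)-2,4-bis(methoxymethoxy)phenyl]ethan-1-ol | C=CC(C)(C)c1cc(-c2oc3cc(OCOC)ccc3c2Cc2cc(CCO)c(OCOC)cc2OCOC)c(OCOC)cc1OCOC | intermediate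
27 | arylacetaldehyde corresponding to 26 (not isolated) | C=CC(C)(C)c1cc(-c2oc3cc(OCOC)ccc3c2Cc2cc(CC=O)c(OCOC)cc2OCOC)c(OCOC)cc1OCOC | intermediate
28 | [5-({2-[2,4-bis(methoxymethoxy)-5-(2-methylbut-3-en-2-yl)phenyl]-6-(methoxymethoxy)-1-benzofuran-3-yl}methyl)-2,4-bis(methoxymethoxy)phenyl]acetic acid | C=CC(C)(C)c1cc(-c2oc3cc(OCOC)ccc3c2Cc2cc(CC(=O)O)c(OCOC)cc2OCOC)c(OCOC)cc1OCOC | intermediate
29 | 2-formyl-5-(methoxymethoxy)-4-(2-methylbut-3-en-2-yl)phenyl ester of acid 28 (not isolated) | C=CC(C)(C)c1cc(-c2oc3cc(OCOC)ccc3c2Cc2cc(CC(=O)Oc3cc(OCOC)c(C(C)(C)C=C)cc3C=O)c(OCOC)cc2OCOC)c(OCOC)cc1OCOC | intermediate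
30 | 3-[5-({2-[2,4-bis(methoxymethoxy)-5-(2-methylbut-3-en-2-yl)phenyl]-6-(methoxymethoxy)-1-benzofuran-3-yl}methyl)-2,4-bis(methoxymethoxy)phenyl]-7-(methoxymethoxy)-6-(2-methylbut-3-en-2-yl)-2H-chromen-2-one | C=CC(C)(C)c1cc(-c2oc3cc(OCOC)ccc3c2Cc2cc(-c3cc4cc(C(C)(C)C=C)c(OCOC)cc4oc3=O)c(OCOC)cc2OCOC)c(OCOC)cc1OCOC | intermediate
31 | 3-[5-({2-[2,4-dihydroxy-5-(2-methylbut-3-en-2-yl)phenyl]-6-hydroxy-1-benzofuran-3-yl}methyl)-2,4-dihydroxyphenyl]-7-hydroxy-6-(2-methylbut-3-en-2-yl)-2H-chromen-2-one (CNP0380243.0) | C=CC(C)(C)c1cc(-c2oc3cc(O)ccc3c2Cc2cc(-c3cc4cc(C(C)(C)C=C)c(O)cc4oc3=O)c(O)cc2O)c(O)cc1O | target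

**Step count and risks**

Total step count: 21. Longest linear sequence: 13 steps (steps 1–6, then 15–21), from 1 to 31.

Steps most likely to fail:

Step 17 (key step). The second, ring-closing C–O coupling may stall after the first arylation, or the arylpalladium species may be diverted into Heck insertion at the terminal alkene or into reduction. Fallback: split the two bond formations between two metals. Setting out from 23, palladium-catalysed alpha-arylation alone with 20 (Pd(OAc)2, Xantphos, NaOt-Bu, toluene, 70 °C) would be stopped at the bromoaryl ketone 24, which is then isolated. A copper-catalysed Ullmann-type intramolecular enolate O-arylation (CuI 10 mol %, K3PO4, DMF, 105 °C) would close the furan and return to the route at 25. New compounds: none F0.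

Step 3 (Claisen rearrangement). Regiocontrol between C5 and C3 may erode, the prenyl group may be lost thermally, or the product may reorganise further (abnormal Claisen shift, addition of the new phenol to its alkene). Fallback: install the 1,1-dimethylallyl group by cross-coupling at a carbon fixed by a halide. Setting out from 1, bromination (Br2, AcOH, rt) should give 5-bromo-2,4-dihydroxybenzaldehyde F1. Double MOM protection (NaH, MOMCl, DMF) would give 5-bromo-2,4-bis(methoxymethoxy)benzaldehyde F2. A branched-selective (gamma) Suzuki–Miyaura coupling with 4,4,5,5-tetramethyl-2-(3-methylbut-2-en-1-yl)-1,3,2-dioxaborolane (Pd(OAc)2, a dialkylbiarylphosphine selected for gamma coupling, K3PO4, THF/H2O, 40 °C) would return to the route at 7. Because 6 is bypassed, 10 would then be made from 7 with methanolic HCl, which removes both MOM groups.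

Step 21 (global deprotection). Six-fold acetal cleavage may stop short, a liberated ortho-phenol may add to its neighbouring alkene under acid, or released formaldehyde equivalents may attack the resorcinol rings. Fallback: exchange acetals for silyl ethers under buffered Lewis-acid conditions. Setting out from 30, Me3SiOTf with 2,2'-bipyridyl (CH2Cl2, 0 °C to rt) should convert each aryl MOM ether into its trimethylsilyl ether, giving the hexakis(trimethylsilyl) ether of the target F3. Hydrolysis with water at rt would return to the route at 31.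

**Further compounds**

F0 | step 17 | none | none
F1 | step 3 | 5-bromo-2,4-dihydroxybenzaldehyde | O=Cc1cc(Br)c(O)cc1O
F2 | step 3 | 5-bromo-2,4-bis(methoxymethoxy)benzaldehyde | O=Cc1cc(Br)c(OCOC)cc1OCOC
F3 | step 21 | hexakis(trimethylsilyl) ether of the target | C=CC(C)(C)c1cc(-c2oc3cc(O[Si](C)(C)C)ccc3c2Cc2cc(-c3cc4cc(C(C)(C)C=C)c(O[Si](C)(C)C)cc4oc3=O)c(O[Si](C)(C)C)cc2O[Si](C)(C)C)c(O[Si](C)(C)C)cc1O[Si](C)(C)C
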